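## Retrosynthetic overview

- The strategy rests on ring A, the benzene ring C4a–C5–C6–C7–C8–C8a. It is cut into three alkynes: C6/C7 from bis(trimethylsilyl)acetylene, and C8/C8a plus C4a/C5 from the two terminal alkynes of a 1,7-diyne. The C4a–C8a bond made in the same step closes ring B (C1–C4, C4a, C8a), whose sp3 carbons C1 (aryl), C2 and C3 (methyl) form the diyne tether and carry all three stereocentres.
- After the ring-forming step the two C–Si bonds at C6 and C7 are turned into C–OMe (boron, then oxygen, then methyl).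
- The diyne is cut at C1: its alkyne comes from a secondary benzylic boronic ester (alkynylation with retention), and the C1–aryl bond from lithiation–borylation of a primary benzoate with an arylboronic ester.
- C2/C3 come from C2-symmetric (2R,3R)-2,3-dimethylbutane-1,4-diol, made by oxidative dimerisation of a propanoyl oxazolidinone. Ring order: stereotriad first in the open chain, then rings B and A together.

Key step: step 9

Assumption: the facial rules known for simple substrates are taken to hold here, namely C–C bond formation anti to the benzyl group of the auxiliary in step 1 and removal of the pro-S hydrogen by s-BuLi/(−)-sparteine in step 6 despite the neighbouring methyl stereocentre.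

## Route

Step 1
Reactants: 1 (S)-4-benzyl-3-propanoyl-1,3-oxazolidin-2-one (two molecules)
Product: 3 (2R,3R)-1,4-bis[(4S)-4-benzyl-2-oxo-1,3-oxazolidin-3-yl]-2,3-dimethylbutane-1,4-dione, via lithium Z-enolate 2 (not isolated)
Conditions: LDA, THF, −78 °C; then CuCl2 (divalent copper), DMF, −78 °C → rt
Reagents that add atoms: lithium diisopropylamide, CC(C)N([Li])C(C)C (lithium of intermediate 2 only)
Why: Oxidative enolate homocoupling joins the two α-carbons, and each new C–C bond should form on the face of the chelated Z-enolate opposite the benzyl group of the auxiliary, as in auxiliary-controlled alkylations, which sets both methyl-bearing centres as R,R (the later C2 and C3).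

Step 2
Reactants: 3 (2R,3R)-1,4-bis[(4S)-4-benzyl-2-oxo-1,3-oxazolidin-3-yl]-2,3-dimethylbutane-1,4-dione
Product: 4 (2R,3R)-2,3-dimethylbutane-1,4-diol
Conditions: LiBH4, MeOH, THF, 0 °C → rt
Reagents that add atoms: none
Why: Reductive cleavage of the two N-acyl oxazolidinones by borohydride should give the primary diol and release the auxiliary without enolising the α-stereocentres.

Step 3
Reactants: 4 (2R,3R)-2,3-dimethylbutane-1,4-diol
Product: 5 (2R,3R)-4-hydroxy-2,3-dimethylbutyl 2,4,6-triisopropylbenzoate
Conditions: 4 (2.5 equiv), NaH, THF, 0 °C; then 2,4,6-triisopropylbenzoyl chloride (1 equiv), rt → 50 °C; excess 4 recovered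
Reagents that add atoms: 2,4,6-triisopropylbenzoyl chloride, CC(C)c1cc(C(C)C)c(C(Cl)=O)c(C(C)C)c1
Why: Monoacylation of a C2-symmetric diol, whose two hydroxyl groups are homotopic, can give only one monoester, and the hindered benzoate is the directing and leaving group needed for the later lithiation–borylation.

Step 4
Reactants: 5 (2R,3R)-4-hydroxy-2,3-dimethylbutyl 2,4,6-triisopropylbenzoate
Product: 6 (2R,3R)-4-iodo-2,3-dimethylbutyl 2,4,6-triisopropylbenzoate
Conditions: I2, PPh3, imidazole, CH2Cl2, 0 °C → rt
Reagents that add atoms: iodine, II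
Why: Appel-type iodination of the primary alcohol is an SN2 displacement at CH2 that touches neither stereocentre nor the hindered ester.

Step 5
Reactants: 6 (2R,3R)-4-iodo-2,3-dimethylbutyl 2,4,6-triisopropylbenzoate; 7 ethynyltrimethylsilane
Product: 8 (2R,3S)-2,3-dimethyl-6-(trimethylsilyl)hex-5-yn-1-yl 2,4,6-triisopropylbenzoate
Conditions: 7, n-BuLi, THF, −78 °C; then 6, DMPU, −78 °C → rt
Reagents that add atoms: none
Why: SN2 alkylation of a lithium acetylide by the primary iodide in a dipolar cosolvent should install the C4a/C5 alkyne carbons, the triisopropylbenzoate being too hindered for acyl attack and the silyl group masking the alkyne C–H for the next step.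

Step 6
Reactants: 8 (2R,3S)-2,3-dimethyl-6-(trimethylsilyl)hex-5-yn-1-yl 2,4,6-triisopropylbenzoate; 9 2-(3,4-dimethoxyphenyl)-4,4,5,5-tetramethyl-1,3,2-dioxaborolane
Product: 12 2-[(1R,2S,3S)-1-(3,4-dimethoxyphenyl)-2,3-dimethyl-6-(trimethylsilyl)hex-5-yn-1-yl]-4,4,5,5-tetramethyl-1,3,2-dioxaborolane, via α-lithiated benzoate 10 (not isolated), via lithium boronate complex 11 (not isolated)
Conditions: s-BuLi, (−)-sparteine, Et2O, −78 °C, 5 h; then 9, −78 °C → 35 °C
Reagents that add atoms: sec-butyllithium, CCC(C)[Li] (lithium of intermediates 10 and 11 only)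
Why: Lithiation–borylation: sparteine-mediated deprotonation removes the pro-S hydrogen next to the ester oxygen, boron adds with retention, and the aryl group then shifts from boron to carbon with inversion as the benzoate leaves (1,2-metallate rearrangement), which sets the benzylic centre (later C1) under reagent control.

Step 7
Reactants: 12 2-[(1R,2S,3S)-1-(3,4-dimethoxyphenyl)-2,3-dimethyl-6-(trimethylsilyl)hex-5-yn-1-yl]-4,4,5,5-tetramethyl-1,3,2-dioxaborolane; 13 bromoethene
Product: 16 (3R,4R,5S)-2-bromo-3-(3,4-dimethoxyphenyl)-4,5-dimethyl-8-(trimethylsilyl)oct-1-en-7-yne, via bromoethenyl boronate complex 14 (not isolated), via β-iodo boronic ester 15 (not isolated)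
Conditions: 13, LDA, THF, −78 °C; then I2, MeOH, −78 °C; then NaOMe, MeOH, −78 °C → rt
Reagents that add atoms: lithium diisopropylamide, CC(C)N([Li])C(C)C (lithium of intermediate 14 only); iodine, II (iodine of intermediate 15 only)
Why: Zweifel-type olefination: 1-bromovinyllithium generated in the presence of 12 adds to boron, iodine triggers the 1,2-shift of the secondary benzylic carbon with retention of configuration, and methoxide-induced anti-elimination of boron and iodide leaves the 2-bromoalkene.

Step 8
Reactants: 16 (3R,4R,5S)-2-bromo-3-(3,4-dimethoxyphenyl)-4,5-dimethyl-8-(trimethylsilyl)oct-1-en-7-yne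
Product: 18 (3S,4R,5S)-3-(3,4-dimethoxyphenyl)-4,5-dimethylocta-1,7-diyne, via desilylated bromoalkene 17 (not isolated)
Conditions: Bu4NF·3H2O, DMF, rt → 60 °C
Reagents that add atoms: none
Why: Fluoride first cleaves the alkynyl C–Si bond and then effects E2 dehydrobromination of the 2-bromo-1-alkene to the terminal alkyne, neither event involving a bond at the benzylic stereocentre.

Step 9
Reactants: 18 (3S,4R,5S)-3-(3,4-dimethoxyphenyl)-4,5-dimethylocta-1,7-diyne; 19 bis(trimethylsilyl)acetylene
Product: 20 (1R,2R,3S)-1-(3,4-dimethoxyphenyl)-2,3-dimethyl-6,7-bis(trimethylsilyl)-1,2,3,4-tetrahydronaphthalene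
Conditions: CpCo(CO)2 (10 mol%), 19 as solvent, reflux (about 135 °C), hν (visible), slow addition of 18 by syringe pump, Ar
Reagents that add atoms: none
Why: Light and heat strip CO from CpCo(CO)2, the CpCo fragment (monovalent cobalt) takes up both terminal alkynes of 18 and couples them oxidatively to a bicyclic cobaltacyclopentadiene (trivalent cobalt), which makes the C4a–C8a bond and closes ring B as a six-membered carbocycle by intramolecular metallacycle formation across the four-carbon tether. Alkyne 19 then coordinates, inserts into a Co–C bond (or adds across the diene in a [4+2] sense), and reductive elimination makes C5–C6 and C7–C8, closing ring A as the arene and returning the CpCo fragment; the nearest known reaction type is the cobalt-mediated [2+2+2] cocyclisation of α,ω-diynes with bis(trimethylsilyl)acetylene, which turns 1,7-diynes into 6,7-disilyltetralins. No stereocentre is created, since the stereotriad sits on saturated tether carbons that take no part in the bond reorganisation, and the non-basic medium should leave the acidic benzylic, propargylic C–H of 18 alone. The selectivity required is cocyclisation of one diyne with one molecule of 19 instead of diyne oligomerisation: the tether pairs the two alkynes of 18 on cobalt, 19 is too crowded to trimerise on its own, it is present as the solvent, and 18 is fed in slowly. Because 19 is symmetrical there is no regiochemical issue, and the two silicon atoms label C6 and C7 as the carbons that will carry oxygen.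

Step 10
Reactants: 20 (1R,2R,3S)-1-(3,4-dimethoxyphenyl)-2,3-dimethyl-6,7-bis(trimethylsilyl)-1,2,3,4-tetrahydronaphthalene
Product: 22 [(5R,6R,7S)-5-(3,4-dihydroxyphenyl)-6,7-dimethyl-5,6,7,8-tetrahydronaphthalene-2,3-diyl]diboronic acid, via aryl bromoborane 21 (not isolated)
Conditions: BBr3 (6 equiv), CH2Cl2, −78 °C → rt; then H2O, 0 °C; crude 22 used directly
Reagents that add atoms: boron tribromide, BrB(Br)Br; water, O
Why: Electrophilic ipso-borodesilylation: BBr3 attacks each silicon-bearing aryl carbon through a β-silyl-stabilised arenium ion and expels Me3SiBr, the excess reagent at the same time cleaves the two aryl methyl ethers of the pendant ring, and hydrolysis should give the bis(boronic acid).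

Step 11
Reactants: 22 [(5R,6R,7S)-5-(3,4-dihydroxyphenyl)-6,7-dimethyl-5,6,7,8-tetrahydronaphthalene-2,3-diyl]diboronic acid
Product: 23 (5R,6R,7S)-5-(3,4-dihydroxyphenyl)-6,7-dimethyl-5,6,7,8-tetrahydronaphthalene-2,3-diol
Conditions: 30% aq. H2O2, NaHCO3, THF/H2O, 0 °C → rt, Ar; then aq. Na2S2O3, dilute HCl
Reagents that add atoms: hydrogen peroxide, OO
Why: Oxidation of arylboronic acids by hydroperoxide (1,2-aryl shift from boron to oxygen, then hydrolysis) should replace each C–B bond by C–OH, the mild buffer and inert atmosphere protecting the two catechols.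

Step 12
Reactants: 23 (5R,6R,7S)-5-(3,4-dihydroxyphenyl)-6,7-dimethyl-5,6,7,8-tetrahydronaphthalene-2,3-diol
Product: 24 (1R,2R,3S)-1-(3,4-dimethoxyphenyl)-6,7-dimethoxy-2,3-dimethyl-1,2,3,4-tetrahydronaphthalene
Conditions: Me2SO4 (excess), K2CO3, acetone, reflux, Ar
Reagents that add atoms: dimethyl sulfate, COS(=O)(=O)OC
Why: Williamson O-methylation of all four phenols should give the tetramethyl ether, the carbonate base being far too weak to touch the C1–H or the other stereocentres.

## Compound list

1 | (S)-4-benzyl-3-propanoyl-1,3-oxazolidin-2-one | CCC(=O)N1[C@@H](Cc2ccccc2)COC1=O | starting material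
2 | lithium (Z)-enolate of 1 (formed in the flask, not isolated) | C/C=C(\O[Li])N1[C@@H](Cc2ccccc2)COC1=O | intermediate
3 | (2R,3R)-1,4-bis[(4S)-4-benzyl-2-oxo-1,3-oxazolidin-3-yl]-2,3-dimethylbutane-1,4-dione | O=C(N1[C@@H](Cc2ccccc2)COC1=O)[C@H](C)[C@@H](C)C(=O)N1[C@@H](Cc2ccccc2)COC1=O | intermediate
4 | (2R,3R)-2,3-dimethylbutane-1,4-diol | OC[C@H](C)[C@@H](C)CO | intermediate
5 | (2R,3R)-4-hydroxy-2,3-dimethylbutyl 2,4,6-triisopropylbenzoate | CC(C)c1cc(C(C)C)c(C(=O)OC[C@H](C)[C@@H](C)CO)c(C(C)C)c1 | intermediate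
6 | (2R,3R)-4-iodo-2,3-dimethylbutyl 2,4,6-triisopropylbenzoate | CC(C)c1cc(C(C)C)c(C(=O)OC[C@H](C)[C@@H](C)CI)c(C(C)C)c1 | intermediate
7 | ethynyltrimethylsilane | C#C[Si](C)(C)C | starting material
8 | (2R,3S)-2,3-dimethyl-6-(trimethylsilyl)hex-5-yn-1-yl 2,4,6-triisopropylbenzoate | CC(C)c1cc(C(C)C)c(C(=O)OC[C@H](C)[C@@H](C)CC#C[Si](C)(C)C)c(C(C)C)c1 | intermediate
9 | 2-(3,4-dimethoxyphenyl)-4,4,5,5-tetramethyl-1,3,2-dioxaborolane | COc1ccc(B2OC(C)(C)C(C)(C)O2)cc1OC | starting material
10 | (1S,2R,3S)-1-lithio-2,3-dimethyl-6-(trimethylsilyl)hex-5-yn-1-yl 2,4,6-triisopropylbenzoate (sparteine complex, not isolated) | CC(C)c1cc(C(C)C)c(C(=O)O[C@@H]([Li])[C@H](C)[C@@H](C)CC#C[Si](C)(C)C)c(C(C)C)c1 | intermediate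
11 | lithium boronate complex from 10 and 9, boron bearing the aryl group and the α-(triisopropylbenzoyloxy)alkyl group (not isolated) | [Li+].COc1ccc([B-]2(OC(C)(C)C(C)(C)O2)[C@H](OC(=O)c2c(C(C)C)cc(C(C)C)cc2C(C)C)[C@H](C)[C@@H](C)CC#C[Si](C)(C)C)cc1OC | intermediate
12 | 2-[(1R,2S,3S)-1-(3,4-dimethoxyphenyl)-2,3-dimethyl-6-(trimethylsilyl)hex-5-yn-1-yl]-4,4,5,5-tetramethyl-1,3,2-dioxaborolane | COc1ccc([C@H](B2OC(C)(C)C(C)(C)O2)[C@H](C)[C@@H](C)CC#C[Si](C)(C)C)cc1OC | intermediate
13 | bromoethene (vinyl bromide) | C=CBr | starting material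
14 | lithium (1-bromoethenyl)boronate complex of 12 (not isolated) | [Li+].COc1ccc([C@H]([B-]2(OC(C)(C)C(C)(C)O2)C(Br)=C)[C@H](C)[C@@H](C)CC#C[Si](C)(C)C)cc1OC | intermediate
15 | 2-[(3R,4R,5S)-2-bromo-3-(3,4-dimethoxyphenyl)-1-iodo-4,5-dimethyl-8-(trimethylsilyl)oct-7-yn-2-yl]-4,4,5,5-tetramethyl-1,3,2-dioxaborolane (either configuration at C2, not isolated) | COc1ccc([C@H](C(Br)(CI)B2OC(C)(C)C(C)(C)O2)[C@H](C)[C@@H](C)CC#C[Si](C)(C)C)cc1OC | intermediate
16 | (3R,4R,5S)-2-bromo-3-(3,4-dimethoxyphenyl)-4,5-dimethyl-8-(trimethylsilyl)oct-1-en-7-yne | COc1ccc([C@H](C(Br)=C)[C@H](C)[C@@H](C)CC#C[Si](C)(C)C)cc1OC | intermediate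
17 | (3R,4R,5S)-2-bromo-3-(3,4-dimethoxyphenyl)-4,5-dimethyloct-1-en-7-yne (not isolated) | COc1ccc([C@H](C(Br)=C)[C@H](C)[C@@H](C)CC#C)cc1OC | intermediate
18 | (3S,4R,5S)-3-(3,4-dimethoxyphenyl)-4,5-dimethylocta-1,7-diyne | COc1ccc([C@H](C#C)[C@H](C)[C@@H](C)CC#C)cc1OC | intermediate
19 | bis(trimethylsilyl)acetylene | C[Si](C)(C)C#C[Si](C)(C)C | starting material
20 | (1R,2R,3S)-1-(3,4-dimethoxyphenyl)-2,3-dimethyl-6,7-bis(trimethylsilyl)-1,2,3,4-tetrahydronaphthalene | COc1ccc([C@@H]2c3cc([Si](C)(C)C)c([Si](C)(C)C)cc3C[C@H](C)[C@H]2C)cc1OC | intermediate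
21 | 2-bromo-5-[(1R,2R,3S)-6,7-bis(dibromoboranyl)-2,3-dimethyl-1,2,3,4-tetrahydronaphthalen-1-yl]-1,3,2-benzodioxaborole (not isolated) | BrB1Oc2ccc([C@@H]3c4cc(B(Br)Br)c(B(Br)Br)cc4C[C@H](C)[C@H]3C)cc2O1 | intermediate
22 | [(5R,6R,7S)-5-(3,4-dihydroxyphenyl)-6,7-dimethyl-5,6,7,8-tetrahydronaphthalene-2,3-diyl]diboronic acid | Oc1ccc([C@@H]2c3cc(B(O)O)c(B(O)O)cc3C[C@H](C)[C@H]2C)cc1O | intermediate
23 | (5R,6R,7S)-5-(3,4-dihydroxyphenyl)-6,7-dimethyl-5,6,7,8-tetrahydronaphthalene-2,3-diol | Oc1ccc([C@@H]2c3cc(O)c(O)cc3C[C@H](C)[C@H]2C)cc1O | intermediate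
24 | (1R,2R,3S)-1-(3,4-dimethoxyphenyl)-6,7-dimethoxy-2,3-dimethyl-1,2,3,4-tetrahydronaphthalene | COc1ccc([C@@H]2c3cc(OC)c(OC)cc3C[C@H](C)[C@H]2C)cc1OC | target

## Step count and risks

Total step count: 12. Longest linear sequence: 12 steps (1 to 24); compounds 7, 9, 13 and 19 enter as purchased building blocks.

The cobalt cocyclisation (step 9) follows a well-known reaction type for 1,7-diynes and is judged less exposed than the three steps below.

Step 8. The fluoride-induced elimination may be accompanied by base-mediated isomerisation of the newly formed benzylic alkyne to an allene, with loss of the C3 stereocentre of the diyne. The fallback sets out from boronic ester 12 and builds the alkyne by carbonyl chemistry instead of elimination. Matteson homologation of 12 with LiCHCl2 (from CH2Cl2 and n-BuLi, THF, −100 °C, then ZnCl2) would give the α-chloro boronic ester F6. Buffered oxidation (NaBO3·4H2O, THF/H2O) would give the α-aryl aldehyde F7, which is used at once. Dibromo-olefination under neutral conditions (CBr4, PPh3, Zn, CH2Cl2, 0 °C; first stage of a Corey–Fuchs sequence) would give the 1,1-dibromoalkene F8. Treatment with n-BuLi (THF, −78 °C) would give the terminal alkyne F9, which still carries the silyl group on the other alkyne. K2CO3 in MeOH then removes that silyl group and the route is rejoined at diyne 18.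

Step 6. Deprotonation next to the ester oxygen may be slowed by the β-methyl branch, so that metalation at the propargylic CH2 beside the silyl alkyne competes and conversion or selectivity at the new benzylic centre falls. The fallback sets out from monoester 5 and brings the second alkyne in only after the boron chemistry. Silylation of 5 (tert-butyldimethylsilyl chloride, imidazole, CH2Cl2) gives the silyl ether F1. Lithiation–borylation of F1 with 9 under the conditions of step 6 gives boronic ester F2, and bromovinylation as in step 7 gives alkenyl bromide F3. Bu4NF·3H2O in DMF removes the silyl ether and eliminates HBr to give the hydroxy alkyne F4. Iodination (I2, PPh3, imidazole) gives iodide F5. Alkylation of lithium acetylide (ethylenediamine complex, DMSO, rt, excess) by F5 rejoins the route at diyne 18.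

Step 10. The second ipso-substitution, next to the first boron group, may stall or be overtaken by protodesilylation from adventitious HBr, which would leave C6 or C7 without oxygen. The fallback sets out from diyne 18 and brings boron in with the third alkyne. The same CpCo(CO)2 cocyclisation, run with 1,2-bis(4,4,5,5-tetramethyl-1,3,2-dioxaborolan-2-yl)ethyne in place of 19, should give the 6,7-diboronic ester F10 with the pendant methyl ethers intact. Oxidation (NaBO3·4H2O, THF/H2O) gives catechol F11, and methylation under the conditions of step 12 rejoins the route at target 24.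

Further compounds

F1 | step 6 | (2R,3R)-4-[(tert-butyldimethylsilyl)oxy]-2,3-dimethylbutyl 2,4,6-triisopropylbenzoate | CC(C)c1cc(C(C)C)c(C(=O)OC[C@H](C)[C@@H](C)CO[Si](C)(C)C(C)(C)C)c(C(C)C)c1
F2 | step 6 | silyl ether analogue of 12 with CH2OSi(t-Bu)Me2 in place of the silylpropargyl group, same spatial arrangement at the three centres | COc1ccc([C@H](B2OC(C)(C)C(C)(C)O2)[C@H](C)[C@@H](C)CO[Si](C)(C)C(C)(C)C)cc1OC
F3 | step 6 | silyl ether analogue of 16 with CH2OSi(t-Bu)Me2 in place of the silylpropargyl group | COc1ccc([C@H](C(Br)=C)[C@H](C)[C@@H](C)CO[Si](C)(C)C(C)(C)C)cc1OC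
F4 | step 6 | 4-(3,4-dimethoxyphenyl)-2,3-dimethylhex-5-yn-1-ol, configuration as in 18 | COc1ccc([C@H](C#C)[C@H](C)[C@@H](C)CO)cc1OC
F5 | step 6 | 4-(3-(3,4-dimethoxyphenyl)-6-iodo-4,5-dimethylhex-1-yne skeleton) iodide from F4, configuration as in 18 | COc1ccc([C@H](C#C)[C@H](C)[C@@H](C)CI)cc1OC
F6 | step 8 | α-chloro boronic ester from one-carbon homologation of 12 (either configuration at the chlorine-bearing carbon) | COc1ccc([C@H](C(Cl)B2OC(C)(C)C(C)(C)O2)[C@H](C)[C@@H](C)CC#C[Si](C)(C)C)cc1OC
F7 | step 8 | 2-(3,4-dimethoxyphenyl)-3,4-dimethyl-7-(trimethylsilyl)hept-6-ynal, configuration as in 12 | COc1ccc([C@H](C=O)[C@H](C)[C@@H](C)CC#C[Si](C)(C)C)cc1OC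
F8 | step 8 | 1,1-dibromo-3-(3,4-dimethoxyphenyl)-4,5-dimethyl-8-(trimethylsilyl)oct-1-en-7-yne | COc1ccc([C@H](C=C(Br)Br)[C@H](C)[C@@H](C)CC#C[Si](C)(C)C)cc1OC
F9 | step 8 | (3S,4R,5S)-3-(3,4-dimethoxyphenyl)-4,5-dimethyl-8-(trimethylsilyl)octa-1,7-diyne | COc1ccc([C@H](C#C)[C@H](C)[C@@H](C)CC#C[Si](C)(C)C)cc1OC
F10 | step 10 | 6,7-bis(4,4,5,5-tetramethyl-1,3,2-dioxaborolan-2-yl) analogue of 20 | COc1ccc([C@@H]2c3cc(B4OC(C)(C)C(C)(C)O4)c(B4OC(C)(C)C(C)(C)O4)cc3C[C@H](C)[C@H]2C)cc1OC
F11 | step 10 | (5R,6R,7S)-5-(3,4-dimethoxyphenyl)-6,7-dimethyl-5,6,7,8-tetrahydronaphthalene-2,3-diol | COc1ccc([C@@H]2c3cc(O)c(O)cc3C[C@H](C)[C@H]2C)cc1OC
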